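## Retrosynthetic overview

1. **18 ⇐ 17:** trans-bromohydroxylation of the ring A 1,3-diene sets C4–Br and C3–OH last.
2. **17 ⇐ 11:** ring A ketone → dienyl triflate → C1 methyl; ring B ketone → C9 methylation → C8 vinyl bromide.
3. **11 ⇐ 10 (key step):** catalytic enantioselective semipinacol ring expansion. The quaternary C5 shifts 1,2 from the carbinol carbon to the enone β-carbon C6, making the C5–C6 bond, the spiro centre and ring A (five → six) at once.
4. **10 ⇐ 6 + 3:** a β-acylvinyl anion equivalent from 3-bromocyclohex-2-enone (4) adds to 2,2-dimethylcyclopent-3-enone (3, made from 1).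
5. **Ring order:** ring B is bought as a six-membered ring; ring A is made from a cyclopentene by the ring expansion.

Convention and assumption: atoms are numbered as in the target name (3S,4S,6S)-4,8-dibromo-1,5,5,9-tetramethylspiro[5.5]undeca-1,8-dien-3-ol (ring A = C1–C6, ring B = C6–C11, C6 spiro); 1 and 4 are taken as commercial.

## Route

Step 1
Reactants: 1 2-methylcyclopent-2-en-1-one
Product: 3 2,2-dimethylcyclopent-3-en-1-one, via potassium dienolate 2 (not isolated)
Conditions: KOt-Bu (1.0 equiv), t-BuOH–THF, 0 °C; MeI (3 equiv), 0 → 25 °C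
Reagents that add atoms: iodomethane, CI
Why: Thermodynamic γ-deprotonation gives the extended dienolate, which is C-methylated at the α-carbon (deconjugative α-alkylation of an enone), creating the gem-dimethyl carbon (future C5) next to the carbonyl and the β,γ-alkene; no stereocentre is formed.

Step 2
Reactants: 4 3-bromocyclohex-2-en-1-one
Product: 6 [(5-bromocyclohexa-1,5-dien-1-yl)oxy](tert-butyl)dimethylsilane, via lithium enolate 5 (not isolated)
Conditions: LiN(i-Pr)2 (1.05 equiv), THF, −78 °C; TBSCl, DMPU, −78 → 0 °C
Reagents that add atoms: tert-butyldimethylsilyl chloride, CC(C)(C)[Si](C)(C)Cl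
Why: Kinetic α′-deprotonation and O-silylation (silyl dienol ether formation) mask the carbonyl so that the vinyl bromide can be lithiated; no stereocentre is formed.

Step 3
Reactants: 6 [(5-bromocyclohexa-1,5-dien-1-yl)oxy](tert-butyl)dimethylsilane; 3 2,2-dimethylcyclopent-3-en-1-one
Product: 10 rac-3-(1-hydroxy-2,2-dimethylcyclopent-3-en-1-yl)cyclohex-2-en-1-one, via dienyllithium 7 (not isolated), via dienylcerium dichloride 8 (not isolated), via silyl dienol ether carbinol 9 (not isolated)
Conditions: t-BuLi (2.0 equiv), Et2O, −78 °C; CeCl3, THF, −78 °C; 3, −78 °C; then 1 M HCl, THF, 0 °C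
Reagents that add atoms: none
Why: Br–Li exchange gives the β-acylvinyl anion equivalent, whose organocerium form adds 1,2 to the hindered, enolisable ketone (organocerium carbonyl addition), and dilute acid hydrolyses the silyl dienol ether to the conjugated enone; the carbinol centre is formed racemic and is destroyed in step 4.

Step 4
Reactants: 10 rac-3-(1-hydroxy-2,2-dimethylcyclopent-3-en-1-yl)cyclohex-2-en-1-one
Product: 11 (6R)-5,5-dimethylspiro[5.5]undec-3-ene-1,8-dione
Conditions: 9-amino-9-deoxy-epi-quinidine·2 CF3CO2H or 9-amino-9-deoxy-epi-quinine·2 CF3CO2H (20 mol %; pseudo-enantiomer chosen for the (6R)-dione), toluene, 40 °C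
Reagents that add atoms: none
Why: Proposed new method: the primary amine condenses with the enone carbonyl to a chiral iminium ion that makes C6 electrophilic; the quaternary, allylic C5 (the better migrating α-carbon of the cyclopentenol) shifts 1,2 from the carbinol carbon C1 to the face of C6 left open by the catalyst while the O–H is lost, giving the C1 ketone, the C5–C6 vicinal quaternary bond, ring A (five → six) and the spiro centre, and because the carbinol carbon becomes sp2 both enantiomers of racemic 10 can converge on (6R)-11, the facial choice resting on the covalently bound catalyst (both nitrogens protonated, so it does not depend on where the hydroxyl sits); the closest known reaction type is the amine-catalysed asymmetric vinylogous α-ketol (semipinacol) rearrangement of 3-(1-hydroxycyclobutyl)cyclohex-2-enones to spiro[4.5]decane-1,7-diones, here extended to a strain-poor cyclopentanol, a quaternary migrating carbon and an unsymmetrical racemic carbinol.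

Step 5
Reactants: 11 (6R)-5,5-dimethylspiro[5.5]undec-3-ene-1,8-dione
Product: 13 (6R)-5,5-dimethyl-8-oxospiro[5.5]undeca-1,3-dien-1-yl trifluoromethanesulfonate, via potassium dienolate 12 (not isolated)
Conditions: KN(SiMe3)2 (1.0 equiv), THF, −78 °C; PhNTf2, −78 → 0 °C
Reagents that add atoms: N-phenylbis(trifluoromethanesulfonimide), O=S(=O)(N(c1ccccc1)S(=O)(=O)C(F)(F)F)C(F)(F)F
Why: The C2 methylene is α to the ring A carbonyl and allylic, hence the most acidic site, so one equivalent of base gives the linear dienolate and O-triflation (enol triflate formation) leaves the ring B ketone and the spiro centre untouched.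

Step 6
Reactants: 13 (6R)-5,5-dimethyl-8-oxospiro[5.5]undeca-1,3-dien-1-yl trifluoromethanesulfonate
Product: 14 (6S)-7,11,11-trimethylspiro[5.5]undeca-7,9-dien-2-one
Conditions: MeZnCl (1.5 equiv), Pd(PPh3)4 (5 mol %), THF, 50 °C
Reagents that add atoms: methylzinc chloride, C[Zn]Cl
Why: Negishi cross-coupling: zerovalent palladium inserts into the dienyl C–OTf bond, and transmetalation with MeZnCl followed by reductive elimination installs the C1 methyl, the ketone being inert to the organozinc (the descriptor changes only because the priorities change).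

Step 7
Reactants: 14 (6S)-7,11,11-trimethylspiro[5.5]undeca-7,9-dien-2-one
Product: 16 (6S)-3,7,11,11-tetramethylspiro[5.5]undeca-7,9-dien-2-one (both epimers at the new methyl-bearing carbon), via lithium enolate 15 (not isolated)
Conditions: LiN(i-Pr)2 (1.1 equiv), THF, −78 °C; MeI, −78 → −20 °C
Reagents that add atoms: iodomethane, CI
Why: Kinetic enolate alkylation: deprotonation occurs at C9, the α-methylene remote from the spiro centre (C7 is neopentylic and shielded), and the new centre is irrelevant because C9 becomes sp2 in step 8.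

Step 8
Reactants: 16 (6S)-3,7,11,11-tetramethylspiro[5.5]undeca-7,9-dien-2-one
Product: 17 (6S)-8-bromo-1,5,5,9-tetramethylspiro[5.5]undeca-1,3,8-triene
Conditions: (PhO)3P, Br2, CH2Cl2, −60 °C; Et3N; 16, −60 °C → reflux
Reagents that add atoms: bromine, BrBr
Why: Deoxybromination of the ketone by the pre-formed halophosphonium reagent gives, after loss of HBr and (PhO)3P=O, the more substituted vinyl bromide C8(Br)=C9(Me) (elimination toward the methine C9, not the neopentylic C7), and the absence of free Br2 spares the diene.

Step 9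
Reactants: 17 (6S)-8-bromo-1,5,5,9-tetramethylspiro[5.5]undeca-1,3,8-triene
Product: 18 (3S,4S,6S)-4,8-dibromo-1,5,5,9-tetramethylspiro[5.5]undeca-1,8-dien-3-ol
Conditions: NBS (1.05 equiv), THF–H2O (4:1), 0 °C, dark
Reagents that add atoms: N-bromosuccinimide, O=C1CCC(=O)N1Br; water, O
Why: Bromohydrin formation (electrophilic 1,2-bromohydroxylation of a diene): Br+ adds to the terminal diene carbon C4 on the face anti to the pseudo-axial C11 methylene of ring B, and water opens the allylic bromonium at C3 anti to bromine and anti to the pseudo-axial C5 methyl (C1 is fully substituted and shielded), giving the trans (3S,4S) bromohydrin while the ring B vinyl bromide is inert.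

## Compound list

1 | 2-methylcyclopent-2-en-1-one | CC1=CCCC1=O | starting material
2 | potassium 2-methylcyclopenta-1,3-dien-1-olate | [K+].[O-]C1=C(C)C=CC1 | intermediate
3 | 2,2-dimethylcyclopent-3-en-1-one | CC1(C)C=CCC1=O | intermediate
4 | 3-bromocyclohex-2-en-1-one | O=C1C=C(Br)CCC1 | starting material
5 | lithium 5-bromocyclohexa-1,5-dien-1-olate | [Li+].[O-]C1=CCCC(Br)=C1 | intermediate
6 | [(5-bromocyclohexa-1,5-dien-1-yl)oxy](tert-butyl)dimethylsilane | CC(C)(C)[Si](C)(C)OC1=CCCC(Br)=C1 | intermediate
7 | [3-(tert-butyldimethylsilyloxy)cyclohexa-1,3-dien-1-yl]lithium | [Li]C1=CC(O[Si](C)(C)C(C)(C)C)=CCC1 | intermediate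
8 | dichloro[3-(tert-butyldimethylsilyloxy)cyclohexa-1,3-dien-1-yl]cerium | Cl[Ce](Cl)C1=CC(O[Si](C)(C)C(C)(C)C)=CCC1 | intermediate
9 | rac-1-[3-(tert-butyldimethylsilyloxy)cyclohexa-1,3-dien-1-yl]-2,2-dimethylcyclopent-3-en-1-ol | CC(C)(C)[Si](C)(C)OC1=CCCC(=C1)C1(O)CC=CC1(C)C | intermediate
10 | rac-3-(1-hydroxy-2,2-dimethylcyclopent-3-en-1-yl)cyclohex-2-en-1-one | O=C1C=C(CCC1)C1(O)CC=CC1(C)C | intermediate
11 | (6R)-5,5-dimethylspiro[5.5]undec-3-ene-1,8-dione | O=C1CC=CC(C)(C)[C@]12CCCC(=O)C2 | intermediate
12 | potassium (6R)-5,5-dimethyl-8-oxospiro[5.5]undeca-1,3-dien-1-olate | [K+].[O-]C1=CC=CC(C)(C)[C@]12CCCC(=O)C2 | intermediate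
13 | (6R)-5,5-dimethyl-8-oxospiro[5.5]undeca-1,3-dien-1-yl trifluoromethanesulfonate | O=S(=O)(OC1=CC=CC(C)(C)[C@]12CCCC(=O)C2)C(F)(F)F | intermediate
14 | (6S)-7,11,11-trimethylspiro[5.5]undeca-7,9-dien-2-one | CC1=CC=CC(C)(C)[C@]12CCCC(=O)C2 | intermediate
15 | lithium (6S)-7,11,11-trimethylspiro[5.5]undeca-2,7,9-trien-2-olate | CC1=CC=CC(C)(C)[C@]12CCC=C([O-])C2.[Li+] | intermediate
16 | (6S)-3,7,11,11-tetramethylspiro[5.5]undeca-7,9-dien-2-one (both C3 epimers) | CC1=CC=CC(C)(C)[C@]12CCC(C)C(=O)C2 | intermediate
17 | (6S)-8-bromo-1,5,5,9-tetramethylspiro[5.5]undeca-1,3,8-triene | CC1=CC=CC(C)(C)[C@]12CCC(C)=C(Br)C2 | intermediate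
18 | (3S,4S,6S)-4,8-dibromo-1,5,5,9-tetramethylspiro[5.5]undeca-1,8-dien-3-ol | CC1=C[C@H](O)[C@@H](Br)C(C)(C)[C@]12CCC(C)=C(Br)C2 | target

## Step count and risks

Total step count: 9.
Longest linear sequence: 8 steps (4 → 6 → 10 → 11 → 13 → 14 → 16 → 17 → 18; the branch from 1 is equally long).

**Step 4 (proposed new step).**
- Risk: the shift releases little ring strain and may stall.
- Risk: it may behave as a kinetic resolution of racemic 10 rather than a convergent process.
- Risk: 10 may fragment by retro-vinylogous aldol.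

Fallback with known chemistry, setting out from 10 and coming back at 11: catalytic asymmetric nucleophilic epoxidation of the enone (aqueous H2O2, chiral primary amine salt, dioxane) gives 6-(1-hydroxy-2,2-dimethylcyclopent-3-en-1-yl)-7-oxabicyclo[4.1.0]heptan-2-one F1 with the epoxide oxygen on the face opposite to the one C5 must enter. BF3·OEt2 in CH2Cl2 at −78 °C then triggers the stereospecific semipinacol rearrangement of this 2,3-epoxy alcohol: C5 migrates anti to the breaking C6–O bond, so both carbinol epimers give the same spiro centre, (6S,7R)-7-hydroxy-5,5-dimethylspiro[5.5]undec-3-ene-1,8-dione F2. Acetylation (Ac2O, DMAP, pyridine) gives (6S,7R)-5,5-dimethyl-1,8-dioxospiro[5.5]undec-3-en-7-yl acetate F3, and SmI2 in THF–MeOH at −78 °C removes the α-acetoxy group to return 11.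

**Step 8.**
- Risk: elimination toward C7 instead of C9.
- Risk: attack of the bromophosphonium reagent or HBr on the acid-sensitive diene.

Fallback, setting out from 16 and coming back at 17: Tf2O with 2,6-di-tert-butyl-4-methylpyridine in CH2Cl2 gives the more substituted enol triflate, (6S)-3,7,11,11-tetramethylspiro[5.5]undeca-2,7,9-trien-2-yl trifluoromethanesulfonate F4. Triflate-to-bromide exchange with the zerovalent nickel catalyst Ni(cod)2 and LiBr in DMA–THF at 25 °C then gives 17 under neutral conditions.

**Step 9.**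
- Risk: the facial selectivity relative to the spiro centre rests on a conformational argument and is not secured by precedent.
- Risk: 1,4-addition of water at C1 may compete.

Further compounds
F1 | step 4 | 6-(1-hydroxy-2,2-dimethylcyclopent-3-en-1-yl)-7-oxabicyclo[4.1.0]heptan-2-one (epoxide configured as in the SMILES, both carbinol epimers) | O=C1CCC[C@]2(O[C@@H]12)C1(O)CC=CC1(C)C
F2 | step 4 | (6S,7R)-7-hydroxy-5,5-dimethylspiro[5.5]undec-3-ene-1,8-dione | O=C1CC=CC(C)(C)[C@]12CCCC(=O)[C@@H]2O
F3 | step 4 | (6S,7R)-5,5-dimethyl-1,8-dioxospiro[5.5]undec-3-en-7-yl acetate | O=C1CC=CC(C)(C)[C@]12CCCC(=O)[C@@H]2OC(C)=O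
F4 | step 8 | (6S)-3,7,11,11-tetramethylspiro[5.5]undeca-2,7,9-trien-2-yl trifluoromethanesulfonate | CC1=CC=CC(C)(C)[C@]12CCC(C)=C(OS(=O)(=O)C(F)(F)F)C2
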